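**Plan**
- Retrosynthesis first removes the angeloyl group (C3–O acyl bond) and lowers C12 to a silyl-protected allylic alcohol. It then cuts C3–C4 of ring A. The C4 tertiary carbinol lies between the C3 carbinol and the C5=C6 alkene of ring B, which is the pattern left by a γ-silyloxyallylboronate (boron on C6, enol ether C5=C4) that attacks a C3 aldehyde through C4.
- Further cuts: C6–B and O–Si (borylcopper addition to a ring-B acetyl enone), C5–C4 (Stille acylation of an enol triflate), C10–C1 (Michael addition to methyl acrylate), C12–O (allylic chlorination of carvone).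
- Forward: ring B is the carvone ring throughout. The C1–C3 chain is attached at C10, C4/C15 at C5 and boron at C6; ring A is closed last by the C3–C4 bond.
- Stereochemistry: C7 from (R)-carvone; C10 from the (R)-1-phenylethylamine imine; C6–B anti to the C7 group; C4 from α-face closure and the enol ether geometry; C3 reset by oxidation and axial hydride delivery; the (Z)-ester from angelic acid.

Key step: step 11

Remark on the chemistry: eudesmane numbering is used for all intermediates. C7 is the carvone stereocentre, C5 the former carvone carbonyl carbon, C10 the methyl-bearing ring carbon, C1–C3 the acrylate-derived chain, C4/C15 the acetyl carbons, C11–C13 the former isopropenyl group with C12 oxygenated, and C14 the methyl on C10. β is the face of C14 and of the C7 side chain. TBS = tert-butyldimethylsilyl, TES = triethylsilyl, Bpin = pinacolatoboryl.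

**Step 1**
Reactants: 1 (R)-carvone
Product: 2 10-chlorocarvone
Conditions: Ca(OCl)2, CO2 (dry ice), CH2Cl2/H2O, 0 °C
Reagents that add atoms: calcium hypochlorite, [Ca+2].[O-]Cl.[O-]Cl
Why: Ene-type allylic chlorination by HOCl (released from Ca(OCl)2 by CO2) takes place only at the electron-rich 1,1-disubstituted isopropenyl alkene and shifts it into the other branch, a standard transformation of carvone that leaves the enone and the ring stereocentre (the later C7) untouched.

**Step 2**
Reactants: 2 10-chlorocarvone
Product: 3 10-acetoxycarvone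
Conditions: KOAc, Bu4NI (cat.), DMF, 60 °C
Reagents that add atoms: potassium acetate, CC(=O)[O-].[K+]
Why: SN2 displacement of the primary allylic chloride by acetate with iodide catalysis (the SN2' pathway would give the same product because the allyl unit is symmetric).

**Step 3**
Reactants: 3 10-acetoxycarvone
Product: 4 10-hydroxycarvone
Conditions: K2CO3 (cat.), MeOH, 0 °C
Reagents that add atoms: none
Why: Carbonate-catalysed transesterification with methanol frees the primary allylic alcohol at low temperature without conjugate addition to the enone.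

**Step 4**
Reactants: 4 10-hydroxycarvone
Product: 5 10-(tert-butyldimethylsilyloxy)carvone
Conditions: TBSCl, imidazole, CH2Cl2, rt
Reagents that add atoms: tert-butyldimethylsilyl chloride, CC(C)(C)[Si](C)(C)Cl
Why: Imidazole-promoted silylation gives a primary allylic TBS ether that is inert to the hydride reagents, amide bases, zerovalent palladium and borylcopper species used later.

**Step 5**
Reactants: 5 10-(tert-butyldimethylsilyloxy)carvone
Product: 7 silyloxy dihydrocarvone (C10 epimer mixture), via lithium enolate 6 (not isolated)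
Conditions: LiBH(s-Bu)3, THF, −78 °C; then H2O
Reagents that add atoms: none
Why: Conjugate hydride reduction of the β-unsubstituted cyclohexenone by LiBH(s-Bu)3 and protonation of the resulting enolate give the saturated ketone; C10 is formed as an epimer mixture that is erased in step 6.

**Step 6**
Reactants: 7 silyloxy dihydrocarvone, 8 (R)-1-phenylethylamine, 9 methyl acrylate
Product: 12 keto ester with quaternary (S)-C10, via ketimine 10 (not isolated), via Michael-adduct imine 11 (not isolated)
Conditions: 8, TsOH (cat.), toluene, reflux (Dean–Stark); then 9, THF, 50 °C; then 10% aq. AcOH, rt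
Reagents that add atoms: water, O
Why: Asymmetric Michael addition of a chiral imine (aza-ene-type reaction of the more substituted secondary enamine tautomer with methyl acrylate, then hydrolysis): the acrylate adds at the methyl-bearing carbon on the enamine face turned away from the phenyl group of the (R)-auxiliary, which sets quaternary C10 as (S) with the C1 chain trans to the C7 substituent, the sense known from 2-methylcyclohexanone and expected to override the weak bias of the remote C7 group.

**Step 7**
Reactants: 12 keto ester
Product: 14 C5=C6 enol triflate, via potassium enolate 13 (not isolated)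
Conditions: KN(SiMe3)2, THF, −78 °C; then PhNTf2, −78 → 0 °C
Reagents that add atoms: N-phenylbis(trifluoromethanesulfonimide), O=S(=O)(N(c1ccccc1)S(=O)(=O)C(F)(F)F)C(F)(F)F
Why: Enolate O-sulfonylation: deprotonation can occur only at C6 because C10 is quaternary and the ketone is far more acidic than the ester, and PhNTf2 converts the potassium enolate into the C5=C6 enol triflate.

**Step 8**
Reactants: 14 enol triflate, 15 tributyl(1-ethoxyvinyl)stannane
Product: 17 ring-B acetyl enone, via ethoxydiene 16 (not isolated)
Conditions: Pd(PPh3)4 (10 mol %), LiCl, CuCl, DMSO, 60 °C; then aq. oxalic acid, THF, 0 °C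
Reagents that add atoms: water, O
Why: Stille coupling of the hindered alkenyl triflate with an acetyl-anion equivalent under LiCl/CuCl acceleration, followed by mild acid hydrolysis of the ethoxydiene, installs C4 and C15 as the acetyl group on C5.

**Step 9**
Reactants: 17 acetyl enone, 18 bis(pinacolato)diboron
Product: 20 C6 allylboronate with C5=C4 triethylsilyl enol ether (methyl ester), via copper enolate 19 (not isolated)
Conditions: CuCl, NaOt-Bu, PBu3, 18 (1.1 equiv each), THF, 0 °C; then 17, Et3SiCl, DMPU, −40 → 0 °C; filtration through deactivated alumina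
Reagents that add atoms: chlorotriethylsilane, CC[Si](Cl)(CC)CC
Why: Borylcopper conjugate addition with chlorosilane capture of the enolate (1,4-silaboration of an enone): pinB–Cu adds to C6 on the α face, anti to the C7 substituent and to the axial C14 methyl, and O-silylation of the enolate born from the s-trans enone (acetyl methyl turned away from quaternary C10) fixes the enol ether with OSiEt3 cis to C10 and CH3 cis to C6.

**Step 10**
Reactants: 20 allylboronate silyl enol ether methyl ester
Product: 22 allylboronate silyl enol ether aldehyde (kept cold and used at once), via aluminium hemiacetal 21 (not isolated)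
Conditions: i-Bu2AlH (1.1 equiv), CH2Cl2, −78 °C; then MeOH, aq. KNaC4H4O6 (potassium sodium tartrate), 0 °C
Reagents that add atoms: none
Why: Partial reduction of a methyl ester by i-Bu2AlH at −78 °C stops at the tetrahedral aluminium hemiacetal, which releases the aldehyde only on cold neutral work-up, while boronic ester, silyl enol ether and silyl ether are inert under these conditions.

**Step 11**
Reactants: 22 allylboronate silyl enol ether aldehyde
Product: 24 3α-hydroxy-4β-triethylsilyloxy bicycle with C5=C6, via C3 O-boronate 23 (not isolated)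
Conditions: toluene (high dilution), 25 → 70 °C; then aq. NaHCO3
Reagents that add atoms: none
Why: Proposed new method: the aldehyde oxygen binds the boron on C6 and C3 bonds to the enol-ether carbon C4 in a closed six-membered transition state (boron, oxygen, C3, C4, C5, C6) while the C6–B bond breaks and the alkene moves to C5=C6, leaving boron on the C3 oxygen until work-up. The closest known reactions are intramolecular allylborations of aldehydes and additions of γ-alkoxy- or γ-silyloxyallylboronates to aldehydes that give 1,2-diol monoethers; the fully substituted γ-carbon and the tether placed on the central allyl carbon are untested, the geometric model being the type 2 intramolecular carbonyl-ene cyclisation with its bicyclo[3.3.1]-like array. Ring A closes in a 6-(enolendo)-exo-trig mode. C4 is controlled by two substrate elements, the tether on C10 and the 6α-boron, which both lie on the α face so that C3 can reach only the α face of C4, and by the enol ether geometry, which turns the OSiEt3 group (cis to C10) into the β-axial and C15 into the α-equatorial substituent; C3 is controlled by the closed transition state, which holds the C3–O bond axial on the α face (3α-OH, anti to the 4β oxygen) and is reset in steps 12 and 13. The step needs allyl transfer through C4 in preference to attack through C5 (Mukaiyama-type aldol) or to bimolecular reaction, which the substrate secures by carrying its own boron as the only Lewis acid next to the tethered aldehyde, supported by high dilution.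

**Step 12**
Reactants: 24 3α-alcohol
Product: 25 C3 ketone
Conditions: Dess–Martin periodinane, CH2Cl2, 0 °C → rt
Reagents that add atoms: none
Why: Dess–Martin oxidation of the hindered axial secondary alcohol gives the C3 ketone under non-basic conditions; C4 is fully substituted, so neither epimerisation nor migration of C5=C6 into conjugation is possible.

**Step 13**
Reactants: 25 C3 ketone
Product: 26 3β-alcohol
Conditions: NaBH4, CeCl3·7H2O, MeOH, −40 → 0 °C
Reagents that add atoms: none
Why: Borohydride reduction under CeCl3 buffering (which keeps the medium non-basic and so suppresses 1,2-silyl migration): hydride is delivered axially from the open α face, anti to the axial 4β-OSiEt3 group that shields the β face, giving the equatorial 3β-alcohol.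

**Step 14**
Reactants: 26 3β-alcohol, 27 angelic acid
Product: 28 3β-angelate
Conditions: 27, 2,4,6-trichlorobenzoyl chloride, Et3N, toluene, rt; then 26, DMAP, toluene, 60 °C
Reagents that add atoms: none
Why: Yamaguchi esterification: the mixed anhydride formed from angelic acid acylates the secondary 3β-alcohol under DMAP catalysis at moderate temperature, conditions under which the (Z)-geometry of the angeloyl group is retained.

**Step 15**
Reactants: 28 3β-angelate bis-silyl ether
Product: 29 3β-angeloyloxy-4β,12-diol
Conditions: HF·pyridine, pyridine, THF, 0 °C → rt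
Reagents that add atoms: none
Why: Fluoride-mediated desilylation with pyridine-buffered HF·pyridine removes the primary TBS ether and the tertiary TES ether in one operation without hydrolysis or migration of the angelate.

**Step 16**
Reactants: 29 diol
Product: 30 C12 enal
Conditions: MnO2, CH2Cl2, rt
Reagents that add atoms: none
Why: MnO2 oxidation is specific for the primary allylic alcohol and gives the 2-substituted acrolein; the tertiary allylic C4 alcohol cannot be oxidised.

**Step 17**
Reactants: 30 enal
Product: 31 C12 acid
Conditions: NaClO2, NaH2PO4, 2-methyl-2-butene, t-BuOH/H2O, 0 °C → rt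
Reagents that add atoms: sodium chlorite, [Na+].[O-]Cl=O
Why: Pinnick oxidation with 2-methyl-2-butene as hypochlorite scavenger converts the enal to the acid under weakly acidic conditions that leave the doubly allylic C7–H and the alkenes in place.

**Step 18**
Reactants: 31 acid
Product: 32 CNP0283268.1
Conditions: MeI, KHCO3, DMF, rt
Reagents that add atoms: iodomethane, CI
Why: SN2 O-methylation of the carboxylate with MeI under bicarbonate, a base too weak to deprotonate C7 or to move the C11=C13 alkene into conjugation with ring B, completes the methyl ester.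

**Compound list**
1 | (R)-carvone | CC1=CC[C@@H](C(C)=C)CC1=O | starting material
2 | 10-chlorocarvone, (5R)-5-(3-chloroprop-1-en-2-yl)-2-methylcyclohex-2-en-1-one | C=C(CCl)[C@H]1CC(=O)C(C)=CC1 | intermediate
3 | 10-acetoxycarvone, 2-[(1R)-4-methyl-5-oxocyclohex-3-en-1-yl]prop-2-en-1-yl acetate | C=C(COC(C)=O)[C@H]1CC(=O)C(C)=CC1 | intermediate
4 | 10-hydroxycarvone, (5R)-5-(3-hydroxyprop-1-en-2-yl)-2-methylcyclohex-2-en-1-one | C=C(CO)[C@H]1CC(=O)C(C)=CC1 | intermediate
5 | 10-(tert-butyldimethylsilyloxy)carvone | C=C(CO[Si](C)(C)C(C)(C)C)[C@H]1CC(=O)C(C)=CC1 | intermediate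
6 | lithium enolate from conjugate reduction of 5 (not isolated) | [Li+].C=C(CO[Si](C)(C)C(C)(C)C)[C@H]1CC([O-])=C(C)CC1 | intermediate
7 | silyloxy dihydrocarvone, (5R)-5-[3-(tert-butyldimethylsilyloxy)prop-1-en-2-yl]-2-methylcyclohexan-1-one (both C2 epimers) | C=C(CO[Si](C)(C)C(C)(C)C)[C@H]1CC(=O)C(C)CC1 | intermediate
8 | (R)-1-phenylethylamine | C[C@@H](N)c1ccccc1 | starting material
9 | methyl acrylate | C=CC(=O)OC | starting material
10 | N-[(R)-1-phenylethyl] ketimine of 7 (not isolated) | C=C(CO[Si](C)(C)C(C)(C)C)[C@H]1CC(=N[C@H](C)c2ccccc2)C(C)CC1 | intermediate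
11 | N-[(R)-1-phenylethyl] ketimine of keto ester 12 (Michael adduct, not isolated) | C=C(CO[Si](C)(C)C(C)(C)C)[C@H]1CC(=N[C@H](C)c2ccccc2)[C@](C)(CCC(=O)OC)CC1 | intermediate
12 | methyl 3-[(1S,4R)-1-methyl-2-oxo-4-[3-(tert-butyldimethylsilyloxy)prop-1-en-2-yl]cyclohexyl]propanoate | C=C(CO[Si](C)(C)C(C)(C)C)[C@H]1CC(=O)[C@](C)(CCC(=O)OC)CC1 | intermediate
13 | potassium C5=C6 enolate of 12 (not isolated) | [K+].C=C(CO[Si](C)(C)C(C)(C)C)[C@H]1C=C([O-])[C@](C)(CCC(=O)OC)CC1 | intermediate
14 | C5=C6 enol triflate of 12 | C=C(CO[Si](C)(C)C(C)(C)C)[C@H]1C=C(OS(=O)(=O)C(F)(F)F)[C@](C)(CCC(=O)OC)CC1 | intermediate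
15 | tributyl(1-ethoxyvinyl)stannane | C=C(OCC)[Sn](CCCC)(CCCC)CCCC | starting material
16 | 5-(1-ethoxyvinyl) diene from Stille coupling (not isolated) | C=C(CO[Si](C)(C)C(C)(C)C)[C@H]1C=C(C(=C)OCC)[C@](C)(CCC(=O)OC)CC1 | intermediate
17 | methyl 3-[(1S,4R)-2-acetyl-1-methyl-4-[3-(tert-butyldimethylsilyloxy)prop-1-en-2-yl]cyclohex-2-en-1-yl]propanoate (ring-B acetyl enone) | C=C(CO[Si](C)(C)C(C)(C)C)[C@H]1C=C(C(C)=O)[C@](C)(CCC(=O)OC)CC1 | intermediate
18 | bis(pinacolato)diboron | CC1(C)OB(OC1(C)C)B1OC(C)(C)C(C)(C)O1 | starting material
19 | copper enolate after borylcupration, 6α-Bpin, oxygen cis to C10 (phosphine not shown, not isolated) | C=C(CO[Si](C)(C)C(C)(C)C)[C@H]1[C@H](B2OC(C)(C)C(C)(C)O2)/C(=C(\C)O[Cu])[C@](C)(CCC(=O)OC)CC1 | intermediate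
20 | ring-B allylboronate (6α-Bpin, trans to the C7 group) with C5=C4 triethylsilyl enol ether (OSiEt3 cis to C10), methyl ester chain on C10 | C=C(CO[Si](C)(C)C(C)(C)C)[C@H]1[C@H](B2OC(C)(C)C(C)(C)O2)/C(=C(\C)O[Si](CC)(CC)CC)[C@](C)(CCC(=O)OC)CC1 | intermediate
21 | diisobutylaluminium methyl hemiacetal of 22 (not isolated) | C=C(CO[Si](C)(C)C(C)(C)C)[C@H]1[C@H](B2OC(C)(C)C(C)(C)O2)/C(=C(\C)O[Si](CC)(CC)CC)[C@](C)(CCC(OC)O[Al](CC(C)C)CC(C)C)CC1 | intermediate
22 | ring-B allylboronate silyl enol ether with the C3 aldehyde chain on C10 (key-step precursor) | C=C(CO[Si](C)(C)C(C)(C)C)[C@H]1[C@H](B2OC(C)(C)C(C)(C)O2)/C(=C(\C)O[Si](CC)(CC)CC)[C@](C)(CCC=O)CC1 | intermediate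
23 | C3 O-pinacolboronate of 24 (not isolated) | C=C(CO[Si](C)(C)C(C)(C)C)[C@H]1C=C2[C@](C)(CC[C@@H](OB3OC(C)(C)C(C)(C)O3)[C@]2(C)O[Si](CC)(CC)CC)CC1 | intermediate
24 | 12-(tert-butyldimethylsilyloxy)-4β-(triethylsilyloxy)eudesma-5,11(13)-dien-3α-ol | C=C(CO[Si](C)(C)C(C)(C)C)[C@H]1C=C2[C@](C)(CC[C@@H](O)[C@]2(C)O[Si](CC)(CC)CC)CC1 | intermediate
25 | 12-(tert-butyldimethylsilyloxy)-4β-(triethylsilyloxy)eudesma-5,11(13)-dien-3-one | C=C(CO[Si](C)(C)C(C)(C)C)[C@H]1C=C2[C@](C)(CCC(=O)[C@]2(C)O[Si](CC)(CC)CC)CC1 | intermediate
26 | 12-(tert-butyldimethylsilyloxy)-4β-(triethylsilyloxy)eudesma-5,11(13)-dien-3β-ol | C=C(CO[Si](C)(C)C(C)(C)C)[C@H]1C=C2[C@](C)(CC[C@H](O)[C@]2(C)O[Si](CC)(CC)CC)CC1 | intermediate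
27 | angelic acid, (Z)-2-methylbut-2-enoic acid | C/C=C(/C)C(=O)O | starting material
28 | 3β-angeloyloxy-12-(tert-butyldimethylsilyloxy)-4β-(triethylsilyloxy)eudesma-5,11(13)-diene | C=C(CO[Si](C)(C)C(C)(C)C)[C@H]1C=C2[C@](C)(CC[C@H](OC(=O)/C(C)=C\C)[C@]2(C)O[Si](CC)(CC)CC)CC1 | intermediate
29 | 3β-angeloyloxyeudesma-5,11(13)-diene-4β,12-diol | C=C(CO)[C@H]1C=C2[C@](C)(CC[C@H](OC(=O)/C(C)=C\C)[C@]2(C)O)CC1 | intermediate
30 | 3β-angeloyloxy-4β-hydroxyeudesma-5,11(13)-dien-12-al | C=C(C=O)[C@H]1C=C2[C@](C)(CC[C@H](OC(=O)/C(C)=C\C)[C@]2(C)O)CC1 | intermediate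
31 | 3β-angeloyloxy-4β-hydroxyeudesma-5,11(13)-dien-12-oic acid | C=C(C(=O)O)[C@H]1C=C2[C@](C)(CC[C@H](OC(=O)/C(C)=C\C)[C@]2(C)O)CC1 | intermediate
32 | CNP0283268.1, methyl 3β-angeloyloxy-4β-hydroxyeudesma-5,11(13)-dien-12-oate, (3S,4R,7R,10S) | C=C(C(=O)OC)[C@H]1C=C2[C@](C)(CC[C@H](OC(=O)/C(C)=C\C)[C@]2(C)O)CC1 | target

**Step count**
Total: 18 steps. Longest linear sequence: 18 steps (1 to 32); compounds 8, 9, 15, 18 and 27 are used as purchased.

**Steps most likely to fail**

Step 11 (proposed new method). Allyl transfer to the aldehyde may be too slow at the fully substituted enol-ether carbon, so that protodeboronation, hydrolysis of the enol ether or enolisation of the aldehyde take over. Closure through a boat-like array or from a minor enol ether isomer would erode the configuration at C4. The fallback uses known chemistry (ring A by Robinson annulation, oxygen delivered to C4 from the C3 hydroxyl); it sets out from ketone 7 through its ketimine 10 and returns at 28. Ketimine 10 is added to ethyl vinyl ketone (THF, 40 °C) to give the Michael-adduct imine F1, which aqueous acetic acid hydrolyses to the 1,5-diketone F2. NaOMe in MeOH closes ring A by aldol condensation to the 4-methyl-4-en-3-one F3. NaBH4/CeCl3·7H2O should reduce F3 from the α face to the 3β-allylic alcohol F4. VO(acac)2/t-BuOOH should epoxidise C4=C5 on the face of the hydroxyl to give the 4β,5β-epoxy alcohol F5, and Yamaguchi esterification with 27 gives the epoxy angelate F6. Et3SiOTf/DBU (silyl triflate–amidine isomerisation of an epoxide to an allylic silyl ether) should open the C5–O bond, away from the electron-poor C3 side, with loss of a C6 proton, the only proton next to C5. This gives 28 with the 4β-silyloxy group and C5=C6, and the route continues with step 15.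

Step 9. Borylcupration of the hindered trisubstituted enone may be slow or occur on the β face, and capture of the enolate on oxygen may be incomplete or give mixed enol ether geometry. The fallback separates the two events; it sets out from 17 and returns at 20. Catalytic β-borylation in protic medium (CuCl, NaOt-Bu, a bisphosphine, 18, MeOH, THF) gives the β-boryl ketone F7 by protonation of the enolate. Soft enolisation under equilibrating conditions (Et3SiOTf, Et3N, CH2Cl2, 0 °C → rt) would then silylate towards C5 to give 20; the terminal enol ether isomer would be removed and recycled by hydrolysis.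

Step 14. Acylation of the hindered alcohol next to the quaternary silyloxy carbon may be slow enough for the angeloyl unit to isomerise to the (E)-form under heat and base. The fallback builds the (Z)-alkene on the ester; it sets out from 26 and returns at 28. DCC/DMAP esterification with 2-[bis(2,2,2-trifluoroethoxy)phosphoryl]propanoic acid gives the phosphonate ester F8. Still–Gennari olefination (KN(SiMe3)2, 18-crown-6, acetaldehyde, THF, −78 °C) then forms the (Z)-2-methylbut-2-enoate 28 directly.

**Further compounds**
F1 | step 11 | N-[(R)-1-phenylethyl] ketimine of diketone F2 (ethyl vinyl ketone Michael adduct) | C=C(CO[Si](C)(C)C(C)(C)C)[C@H]1CC(=N[C@H](C)c2ccccc2)[C@](C)(CCC(=O)CC)CC1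
F2 | step 11 | (2S,5R)-2-methyl-2-(3-oxopentyl)-5-[3-(tert-butyldimethylsilyloxy)prop-1-en-2-yl]cyclohexan-1-one (1,5-diketone) | C=C(CO[Si](C)(C)C(C)(C)C)[C@H]1CC(=O)[C@](C)(CCC(=O)CC)CC1
F3 | step 11 | 12-(tert-butyldimethylsilyloxy)eudesma-4,11(13)-dien-3-one | C=C(CO[Si](C)(C)C(C)(C)C)[C@H]1CC2=C(C)C(=O)CC[C@]2(C)CC1
F4 | step 11 | 12-(tert-butyldimethylsilyloxy)eudesma-4,11(13)-dien-3β-ol | C=C(CO[Si](C)(C)C(C)(C)C)[C@H]1CC2=C(C)[C@@H](O)CC[C@]2(C)CC1
F5 | step 11 | 4β,5β-epoxy-12-(tert-butyldimethylsilyloxy)eudesm-11(13)-en-3β-ol | C=C(CO[Si](C)(C)C(C)(C)C)[C@H]1C[C@]23O[C@@]2(C)[C@@H](O)CC[C@]3(C)CC1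
F6 | step 11 | 3β-angeloyloxy-4β,5β-epoxy-12-(tert-butyldimethylsilyloxy)eudesm-11(13)-ene | C=C(CO[Si](C)(C)C(C)(C)C)[C@H]1C[C@]23O[C@@]2(C)[C@@H](OC(=O)/C(C)=C\C)CC[C@]3(C)CC1
F7 | step 9 | β-boryl ketone, 6α-Bpin adduct of 17 (C5 epimer mixture) | C=C(CO[Si](C)(C)C(C)(C)C)[C@H]1[C@H](B2OC(C)(C)C(C)(C)O2)C(C(C)=O)[C@](C)(CCC(=O)OC)CC1
F8 | step 14 | 3β-[2-[bis(2,2,2-trifluoroethoxy)phosphoryl]propanoyloxy] derivative of 26 | C=C(CO[Si](C)(C)C(C)(C)C)[C@H]1C=C2[C@](C)(CC[C@H](OC(=O)C(C)P(=O)(OCC(F)(F)F)OCC(F)(F)F)[C@]2(C)O[Si](CC)(CC)CC)CC1
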